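**Plan**

- Ring names: ring A is the 2,2-dimethylpyran on the first quinolone, ring B the bridging pyran on the second quinolone, ring C the cyclohexene.
- Cuts: ring C is opened at the CH2–CH(quinolone) bond and at the bond from the methyl-bearing bridgehead to the alkene CH. The same operation releases the ring B O–C(Me) bond and the C3–CH bond of the second quinolone.
- Enabling feature: the methyl-bearing bridgehead carries the ring B oxygen, so with the bridging CH2 it is a masked acetone unit. Ring B is then the hetero-Diels–Alder adduct of a 3-alkylidenequinoline-2,4-dione (O=C4–C3=CH), and the ring C alkene is the end of the ring A oxy-diene O–C4=C3–C=CH2, nucleophilic at CH2.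
- Forward order: quinolone from aniline and malonate; ring A by aryl ether formation and 6-exo Heck closure; then rings B and C in one pot from the ring A aldehyde, a second quinolone and 2-methoxypropene.
- Stereochemistry: the ring A/ring C fusion CH comes from Sharpless epoxidation of prenol and an invertive epoxide opening. Both bridgeheads are set from it in the last step (allylic 1,3-strain face selection, then the bridging constraint).

Key step: step 12

Assumption: 2,3-dimethoxyaniline, diethyl malonate, 3-methylbut-2-en-1-ol and 2-methoxypropene are taken as commercial, and the configuration set in step 6 is not touched again before step 11.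

**Route**

Step 1
Reactants: 1 2,3-dimethoxyaniline
Product: 2 2,3-dimethoxy-N-methylaniline
Conditions: (CH2O)n, NaOMe, MeOH, reflux; then NaBH4, reflux
Reagents that add atoms: paraformaldehyde (formaldehyde), C=O
Why: Reductive mono-N-methylation, in which the N-(methoxymethyl)aniline formed under NaOMe is reduced by NaBH4 and a second alkylation is avoided.

Step 2
Reactants: 2 2,3-dimethoxy-N-methylaniline; 3 diethyl malonate
Product: 4 4-hydroxy-7,8-dimethoxy-1-methylquinolin-2(1H)-one
Conditions: Ph2O, 250 °C, EtOH distilled off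
Reagents that add atoms: none
Why: Thermal condensation of an N-alkylaniline with a malonic ester (amide formation, then cyclising acylation) is the classical 4-hydroxy-2-quinolone synthesis, and only one ortho position is free, so the 7,8-dimethoxy isomer must form.

Step 3
Reactants: 4 4-hydroxy-7,8-dimethoxy-1-methylquinolin-2(1H)-one
Product: 5 4-chloro-7,8-dimethoxy-1-methylquinolin-2(1H)-one
Conditions: POCl3, 90 °C
Reagents that add atoms: phosphoryl chloride, O=P(Cl)(Cl)Cl
Why: Deoxychlorination of the vinylogous acid OH, with the N-methyl lactam carbonyl unable to aromatise and therefore retained.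

Step 4
Reactants: 6 3-methylbut-2-en-1-ol (prenol)
Product: 7 [(2S)-3,3-dimethyloxiran-2-yl]methanol
Conditions: Ti(OiPr)4 (cat.), L-(+)-diisopropyl tartrate (cat.), t-BuOOH, 4 Å MS, CH2Cl2, −20 °C
Reagents that add atoms: tert-butyl hydroperoxide, CC(C)(C)OO
Why: Sharpless asymmetric epoxidation of a primary allylic alcohol, where the L-(+)-tartrate complex delivers oxygen to the face that gives the 2S epoxide.

Step 5
Reactants: 7 [(2S)-3,3-dimethyloxiran-2-yl]methanol
Product: 8 tert-butyl{[(2S)-3,3-dimethyloxiran-2-yl]methoxy}diphenylsilane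
Conditions: TBDPSCl, imidazole, CH2Cl2, 0 °C → rt
Reagents that add atoms: tert-butyl(chloro)diphenylsilane, CC(C)(C)[Si](Cl)(c1ccccc1)c1ccccc1
Why: Silylation of the primary alcohol with a bulky group that cannot migrate to the tertiary alkoxide of step 7 and survives steps 6 to 9.

Step 6
Reactants: 8 tert-butyl{[(2S)-3,3-dimethyloxiran-2-yl]methoxy}diphenylsilane
Product: 9 (3R)-3-({[tert-butyl(diphenyl)silyl]oxy}methyl)-2-methylpent-4-en-2-ol
Conditions: CH2=CHMgBr, CuI (cat.), THF, −20 → 0 °C
Reagents that add atoms: vinylmagnesium bromide, C=C[Mg]Br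
Why: Copper-catalysed Grignard opening of the epoxide by SN2 attack at the secondary carbon (the tertiary carbon is blocked), with inversion, which sets the future ring-fusion stereocentre.

Step 7
Reactants: 9 (3R)-3-({[tert-butyl(diphenyl)silyl]oxy}methyl)-2-methylpent-4-en-2-ol; 5 4-chloro-7,8-dimethoxy-1-methylquinolin-2(1H)-one
Product: 10 4-{[(3R)-3-({[tert-butyl(diphenyl)silyl]oxy}methyl)-2-methylpent-4-en-2-yl]oxy}-7,8-dimethoxy-1-methylquinolin-2(1H)-one
Conditions: NaH, DMF, 0 → 50 °C
Reagents that add atoms: none
Why: Addition–elimination (SNAr) of the sodium alkoxide at C4 of the 4-chloro-2-quinolone, a vinylogous carbamoyl chloride, with no other free hydroxyl to compete.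

Step 8
Reactants: 10 the aryl ether
Product: 11 4-{[(3R)-3-({[tert-butyl(diphenyl)silyl]oxy}methyl)-2-methylpent-4-en-2-yl]oxy}-3-iodo-7,8-dimethoxy-1-methylquinolin-2(1H)-one
Conditions: NIS, DMF, rt, dark
Reagents that add atoms: N-iodosuccinimide, O=C1CCC(=O)N1I
Why: Electrophilic iodination at C3, the β-carbon of the vinylogous carbamate and the most nucleophilic position, under acid-free conditions that spare the tertiary ether.

Step 9
Reactants: 11 the 3-iodo ether
Product: 12 (3R)-3-({[tert-butyl(diphenyl)silyl]oxy}methyl)-7,8-dimethoxy-2,2,6-trimethyl-4-methylidene-3,4-dihydro-2H-pyrano[3,2-c]quinolin-5(6H)-one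
Conditions: Pd(OAc)2 (cat.), PPh3, Ag2CO3, MeCN, 70 °C
Reagents that add atoms: none
Why: 6-exo-trig intramolecular Mizoroki–Heck reaction, in which the only β-hydrogen of the CH2–Pd intermediate sits on the newly bonded carbon, so the exocyclic methylene forms, while Ag2CO3 suppresses Pd–H re-addition and so protects the adjacent stereocentre.

Step 10
Reactants: 12 the silyl ether
Product: 13 (3R)-3-(hydroxymethyl)-7,8-dimethoxy-2,2,6-trimethyl-4-methylidene-3,4-dihydro-2H-pyrano[3,2-c]quinolin-5(6H)-one
Conditions: TBAF, AcOH, THF, 0 °C → rt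
Reagents that add atoms: none
Why: Fluoride cleavage of the silyl ether, buffered so that the allylic stereocentre does not meet strong base.

Step 11
Reactants: 13 the primary alcohol
Product: 14 (3S)-7,8-dimethoxy-2,2,6-trimethyl-4-methylidene-5-oxo-3,4,5,6-tetrahydro-2H-pyrano[3,2-c]quinoline-3-carbaldehyde
Conditions: Dess–Martin periodinane, NaHCO3, CH2Cl2, 0 °C; used at once without purification
Reagents that add atoms: none
Why: Buffered Dess–Martin oxidation is neither basic nor acidic, so the α-branched β,γ-unsaturated aldehyde should form without epimerisation or alkene migration.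

Step 12
Reactants: 14 the ring A aldehyde; 4 4-hydroxy-7,8-dimethoxy-1-methylquinolin-2(1H)-one; 15 2-methoxypropene (excess)
Product: 18 CNP0237003.1 (target), via quinone methide 16 (not isolated), via methyl ketal 17 (not isolated)
Conditions: ethylenediammonium diacetate (EDDA, cat.), 4 Å MS, MeCN, 0 °C → rt; then solvent exchange to CH2Cl2, 2,6-di-tert-butyl-4-methylpyridine (DTBMP), TMSOTf, −78 → −30 °C
Reagents that add atoms: none
Why: Proposed new method: Knoevenagel condensation of 14 with C3–H of 4 gives the 3-alkylidenequinoline-2,4-dione 16, whose O=C4–C3=CH oxadiene adds the enol ether 15 in an inverse-demand hetero-Diels–Alder reaction, forming the CH2–CH bond and the ring B ketal 17 (closest known type: the Tietze three-component domino Knoevenagel/hetero-Diels–Alder reaction of 4-hydroxycoumarins and 4-hydroxyquinolones with aldehydes and enol ethers). TMSOTf then ionises 17 to the oxocarbenium ion at the methyl-bearing carbon, the terminal CH2 of the ring A oxy-diene attacks it, and loss of a proton from the new ring CH2 gives the ring C alkene (closest known type: ketal-initiated Prins, that is oxocarbenium–alkene, cyclisation). Ring B closes by the [4+2] cycloaddition and ring C by a 6-endo-trig cation–alkene closure that creates the 2-oxabicyclo[3.3.1]nonene. The CH bridgehead is set in the cycloaddition by the ring-fusion stereocentre: allylic 1,3-strain holds its C–H in the plane of the alkylidene and 15 adds anti to the bulky CMe2–O carbon, which places the second quinolone anti to that carbon as in the target, and the methyl-bearing bridgehead then follows from the bridging geometry because the ring A substituent must be axial on ring B for closure. The step needs the C4 ketone oxygen, not the lactam oxygen, as diene terminus (the usual preference, and the ketals can re-equilibrate under the acid), and proton loss from the new CH2 and not from the ring-fusion CH (that C–H lies near the nodal plane of the cation, and DTBMP takes up the proton at low temperature).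

**Compound list**

1 | 2,3-dimethoxyaniline | Nc1cccc(OC)c1OC | starting material
2 | 2,3-dimethoxy-N-methylaniline | CNc1cccc(OC)c1OC | intermediate
3 | diethyl malonate | CCOC(=O)CC(=O)OCC | starting material
4 | 4-hydroxy-7,8-dimethoxy-1-methylquinolin-2(1H)-one | COc1ccc2c(O)cc(=O)n(C)c2c1OC | intermediate
5 | 4-chloro-7,8-dimethoxy-1-methylquinolin-2(1H)-one | COc1ccc2c(Cl)cc(=O)n(C)c2c1OC | intermediate
6 | 3-methylbut-2-en-1-ol (prenol) | CC(C)=CCO | starting material
7 | [(2S)-3,3-dimethyloxiran-2-yl]methanol | OC[C@@H]1OC1(C)C | intermediate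
8 | tert-butyl{[(2S)-3,3-dimethyloxiran-2-yl]methoxy}diphenylsilane | CC(C)(C)[Si](OC[C@@H]1OC1(C)C)(c1ccccc1)c1ccccc1 | intermediate
9 | (3R)-3-({[tert-butyl(diphenyl)silyl]oxy}methyl)-2-methylpent-4-en-2-ol | CC(C)(C)[Si](OC[C@@H](C=C)C(C)(C)O)(c1ccccc1)c1ccccc1 | intermediate
10 | 4-{[(3R)-3-({[tert-butyl(diphenyl)silyl]oxy}methyl)-2-methylpent-4-en-2-yl]oxy}-7,8-dimethoxy-1-methylquinolin-2(1H)-one | CC(C)(C)[Si](OC[C@@H](C=C)C(C)(C)Oc1cc(=O)n(C)c2c(OC)c(OC)ccc12)(c1ccccc1)c1ccccc1 | intermediate
11 | 4-{[(3R)-3-({[tert-butyl(diphenyl)silyl]oxy}methyl)-2-methylpent-4-en-2-yl]oxy}-3-iodo-7,8-dimethoxy-1-methylquinolin-2(1H)-one | CC(C)(C)[Si](OC[C@@H](C=C)C(C)(C)Oc1c(I)c(=O)n(C)c2c(OC)c(OC)ccc12)(c1ccccc1)c1ccccc1 | intermediate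
12 | (3R)-3-({[tert-butyl(diphenyl)silyl]oxy}methyl)-7,8-dimethoxy-2,2,6-trimethyl-4-methylidene-3,4-dihydro-2H-pyrano[3,2-c]quinolin-5(6H)-one | CC(C)(C)[Si](OC[C@@H]1C(C)(C)Oc2c(C1=C)c(=O)n(C)c3c(OC)c(OC)ccc23)(c1ccccc1)c1ccccc1 | intermediate
13 | (3R)-3-(hydroxymethyl)-7,8-dimethoxy-2,2,6-trimethyl-4-methylidene-3,4-dihydro-2H-pyrano[3,2-c]quinolin-5(6H)-one | OC[C@@H]1C(C)(C)Oc2c(C1=C)c(=O)n(C)c3c(OC)c(OC)ccc23 | intermediate
14 | (3S)-7,8-dimethoxy-2,2,6-trimethyl-4-methylidene-5-oxo-3,4,5,6-tetrahydro-2H-pyrano[3,2-c]quinoline-3-carbaldehyde | O=C[C@@H]1C(C)(C)Oc2c(C1=C)c(=O)n(C)c3c(OC)c(OC)ccc23 | intermediate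
15 | 2-methoxypropene | COC(C)=C | starting material
16 | 3-{[(3S)-7,8-dimethoxy-2,2,6-trimethyl-4-methylidene-5-oxo-3,4,5,6-tetrahydro-2H-pyrano[3,2-c]quinolin-3-yl]methylidene}-7,8-dimethoxy-1-methylquinoline-2,4(1H,3H)-dione (alkylidene geometry not defined) | O=C1c2ccc(OC)c(OC)c2N(C)C(=O)C1=C[C@@H]3C(C)(C)Oc4c(C3=C)c(=O)n(C)c5c(OC)c(OC)ccc45 | intermediate
17 | (4R)-4-[(3S)-7,8-dimethoxy-2,2,6-trimethyl-4-methylidene-5-oxo-3,4,5,6-tetrahydro-2H-pyrano[3,2-c]quinolin-3-yl]-2,7,8-trimethoxy-2,6-dimethyl-3,4-dihydro-2H-pyrano[3,2-c]quinolin-5(6H)-one (both epimers at the ketal carbon) | COC1(C)C[C@@H](c2c(O1)c3ccc(OC)c(OC)c3n(C)c2=O)[C@@H]4C(C)(C)Oc5c(C4=C)c(=O)n(C)c6c(OC)c(OC)ccc56 | intermediate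
18 | CNP0237003.1: two 7,8-dimethoxy-1-methylquinolin-2-one units joined through a 2-oxabicyclo[3.3.1]non-7-ene (rings B and C) whose alkene carbon and adjacent CH are shared with the 2,2-dimethylpyran ring A; S at the methyl-bearing bridgehead, R at the CH bridgehead, S at the ring A/ring C fusion CH | COc1ccc2c3c(c(=O)n(C)c2c1OC)C1=C[C@]2(C)C[C@@H](c4c(c5ccc(OC)c(OC)c5n(C)c4=O)O2)[C@@H]1C(C)(C)O3 | target

**Count and risks**

Total steps: 12. Longest linear sequence: 9 steps (steps 4 to 12 from 6; equally steps 1, 2, 3 and 7 to 12 from 1).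

Steps most likely to fail:

1. Step 12 (proposed new method). What may go wrong:
   - epimerisation of the aldehyde, or migration of its alkene into conjugation, under the amine salt;
   - tautomerisation of the quinone methide to the alkenyl-quinolone, which erases the ring-fusion centre;
   - addition of a second molecule of 4 to the quinone methide;
   - poor face selectivity at the new CH bridgehead;
   - cycloaddition through the lactam oxygen;
   - proton loss toward the ring-fusion carbon in the last stage.

   Fallback, in reactions of known type, from 14 back to the route at 17: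
   - Wittig olefination of 14 with 1-(triphenylphosphoranylidene)propan-2-one (CH2Cl2, rt) would give the enone (3E)-4-[(3S)-7,8-dimethoxy-2,2,6-trimethyl-4-methylidene-5-oxo-3,4,5,6-tetrahydro-2H-pyrano[3,2-c]quinolin-3-yl]but-3-en-2-one F1.
   - Conjugate addition of 4 to F1 under primary-amine catalysis (the matching enantiomer of 1,2-diphenylethane-1,2-diamine, AcOH, THF), the reaction used for warfarin-type adducts, would set the CH bridgehead under catalyst control. It would give 4-hydroxy-3-{(1R)-1-[(3S)-7,8-dimethoxy-2,2,6-trimethyl-4-methylidene-5-oxo-3,4,5,6-tetrahydro-2H-pyrano[3,2-c]quinolin-3-yl]-3-oxobutyl}-7,8-dimethoxy-1-methylquinolin-2(1H)-one F2, in equilibrium with its cyclic hemiketal.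
   - HC(OMe)3, MeOH and pyridinium p-toluenesulfonate would turn F2 into the methyl ketal 17, now isolated.
   - TMSOTf and DTBMP in CH2Cl2 would then close ring C to 18 as a separate ketal-initiated Prins cyclisation.

2. Step 9. What may go wrong: migration of the exocyclic alkene into ring A by re-addition of Pd–H (with loss of the stereocentre), 7-endo closure, or reductive loss of iodine.

   Fallback from 8 back to the route at 12:
   - Opening of 8 with LiC≡CH·H2NCH2CH2NH2 in DMSO (SN2 at the secondary carbon, inversion) would give (3R)-3-({[tert-butyl(diphenyl)silyl]oxy}methyl)-2-methylpent-4-yn-2-ol F3.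
   - Its sodium alkoxide and 5 (NaH, DMF) would give 4-{[(3R)-3-({[tert-butyl(diphenyl)silyl]oxy}methyl)-2-methylpent-4-yn-2-yl]oxy}-7,8-dimethoxy-1-methylquinolin-2(1H)-one F4.
   - Ph3PAuNTf2 (cat.) in CH2Cl2 at rt would effect a 6-exo-dig hydroarylation of the terminal alkyne by C3 of the quinolone. This gives 12 with no palladium hydride present and without the iodide 11.

3. Step 7. What may go wrong: slow substitution by the hindered tertiary alkoxide, with decomposition of the chloride on prolonged heating.

   Fallback from 9 and 5 back to the route at 10: the C–O bond would be made by palladium-catalysed cross-coupling in place of addition–elimination. The sodium alkoxide of 9 and 5 would be heated with Pd2(dba)3 and 2-(di-tert-butylphosphino)-1,1'-binaphthyl in toluene at 80–100 °C. The ether then forms by reductive elimination from an arylpalladium alkoxide of divalent palladium, and a tertiary alkoxide has no hydrogen for β-hydride elimination. No new compound is made.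

Further compounds
F1 | step 12 | (3E)-4-[(3S)-7,8-dimethoxy-2,2,6-trimethyl-4-methylidene-5-oxo-3,4,5,6-tetrahydro-2H-pyrano[3,2-c]quinolin-3-yl]but-3-en-2-one | CC(=O)/C=C/[C@@H]1C(C)(C)Oc2c(C1=C)c(=O)n(C)c3c(OC)c(OC)ccc23
F2 | step 12 | 4-hydroxy-3-{(1R)-1-[(3S)-7,8-dimethoxy-2,2,6-trimethyl-4-methylidene-5-oxo-3,4,5,6-tetrahydro-2H-pyrano[3,2-c]quinolin-3-yl]-3-oxobutyl}-7,8-dimethoxy-1-methylquinolin-2(1H)-one | CC(=O)C[C@@H](c1c(O)c2ccc(OC)c(OC)c2n(C)c1=O)[C@@H]3C(C)(C)Oc4c(C3=C)c(=O)n(C)c5c(OC)c(OC)ccc45
F3 | step 9 | (3R)-3-({[tert-butyl(diphenyl)silyl]oxy}methyl)-2-methylpent-4-yn-2-ol | CC(C)(C)[Si](OC[C@@H](C#C)C(C)(C)O)(c1ccccc1)c1ccccc1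
F4 | step 9 | 4-{[(3R)-3-({[tert-butyl(diphenyl)silyl]oxy}methyl)-2-methylpent-4-yn-2-yl]oxy}-7,8-dimethoxy-1-methylquinolin-2(1H)-one | CC(C)(C)[Si](OC[C@@H](C#C)C(C)(C)Oc1cc(=O)n(C)c2c(OC)c(OC)ccc12)(c1ccccc1)c1ccccc1
F0 | step 7 | none | none
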